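The constants used here are assumed; the result is computed.

Target was the product I wanted from the substrate, and the question was what stood where in three flasks that differ in their time.

| setting | east | north-west | west |
|---|---|---|---|
| substrate | 0.50 M | 0.50 M | 0.50 M |
| time | 2.0 h | 3.0 h | 5.0 h |

    substrate → intermediate A (k1 = 0.00121 /s)
    intermediate B → intermediate C (k2 = 9.43 × 10⁻⁴ /s)
    intermediate C → side product (k3 = 0.00144 /s)
    intermediate C → target (k4 = 3.54 × 10⁻⁴ /s)
    intermediate B → decomposed reagent (k5 = 6.38 × 10⁻⁴ /s)
    intermediate A → intermediate B (k6 = 9.75 × 10⁻⁵ /s)

- which of these there is most of at the end, counted by the substrate in it, east (intermediate B / target / intermediate A / side product)
- which of these there is most of at the end, counted by the substrate in it, north-west (intermediate B / target / intermediate A / side product)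
- which of these there is most of at the end, counted by the substrate in it, west (intermediate B / target / intermediate A / side product)
- how much there is at the end of the one of these that leads, in percent of the substrate charged: east
- how much there is at the end of the one of these that leads, in percent of the substrate charged: north-west
- how much there is at the end of the one of these that leads, in percent of the substrate charged: west

I kept a ledger on the substrate, the one thing charged. A mole of it entered intermediate A with a life of 0.230 h, and there it waited, for intermediate A leaves with a life of 2.85 h, much longer. So the step from intermediate A to intermediate B was the rate-limiting step, and [intermediate A] was the one concentration that set the flow onward, at first order.

Past that point the books are shares. Two first-order steps compete on the same [intermediate B], so that concentration cancels: 59.6% goes on to intermediate C and 40.4% to decomposed reagent. At intermediate C, likewise, 80.3% of what arrives becomes side product. Multiplied, these gave 47.9%, which I call the side-product share: the part of whatever has left intermediate A that ends as side product.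

| Entry | Share of what left intermediate A |
|---|---|
| side product | 47.9% |
| target | 11.8% |
| decomposed reagent | 40.4% |

The books closed at 100%.

My reckoning left 0.0165% of the substrate at the end of east, so at each reading I took the late form of the two-step solution: [intermediate A] is the charge times 1.09 times the decay on its own long life, and that factor is a constant of the formula, not a height the flask reached. That left 53.9% in east, 37.9% in north-west and 18.8% in west. The share applied to the remainder put side product at 22.1%, 29.7% and 38.9%. These figures run high, since they book as finished what still sits in intermediates B and C. Even so, I committed: intermediate A leads in east and north-west, side product in west, with target behind side product.

The forecast named intermediate A at 53.9% for east, intermediate A at 37.9% for north-west and side product at 37.7% for west, lower than my west figure, and it held that “target stays well behind”.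

The flasks gave intermediate A at 53.9% in east, intermediate A at 37.9% in north-west and side product at 37.7% in west. In west, intermediate A still held 18.8% at the reading, and my side-product figure stood 1.2 percentage points above the flask. The west flask left until 8.0 h had intermediate A down to 6.56%, so the side-product share put side product there at 44.8%, and that flask read 44.3%.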